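The plan rests on cutting the dihydropyranone ring (O1, C2=O, C3=C4, C5, C6; side chain C1'–C10' from C6) at C3=C4. This is the only alkene in the ring and it is conjugated to the C2 carbonyl. It can therefore arise from an acrylate on the C6 oxygen and an allyl group (C5, C4 and a terminal CH2) on C6. One ring-closing metathesis forms C3=C4, closes the six-membered lactone and expels ethylene, leaving all four stereocentres and the cis C1'=C2' alkene untouched. The precursor is an open-chain triene with the C6 acrylate, the C4'/C6' syn-diol acetonide and the C8' acetate already in place, so only acetonide hydrolysis follows.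

Key step: step 16

Remark on the chemistry: the SMILES is read as (6S,1'Z,4'R,6'R,8'R), so C4'/C6' are syn and C6'/C8' are anti. Target locants are used for all intermediates. The CIP letters at C4' and C6' change with the neighbouring groups, although the spatial arrangement never does. PMB = 4-methoxybenzyl, Ipc = isopinocampheyl.

Step 1
Reactants: 1 3-phenylpropanal; 2 allylmagnesium bromide
Product: 4 (3R)-1-phenylhex-5-en-3-ol, via diisopinocampheylborinate 3 (not isolated)
Conditions: (−)-Ipc2BOMe [from (+)-α-pinene], 2, Et2O, 0 °C to rt; 1, −78 °C; then aq. NaOH, H2O2, rt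
Reagents that add atoms: none
Why: Brown allylboration, in which the B-allyl reagent formed in the flask adds through a closed chair transition state whose Ipc groups leave only the Si face of the aldehyde open, which sets C8' as R, and alkaline peroxide then frees the alcohol from boron.

Step 2
Reactants: 4 (3R)-1-phenylhex-5-en-3-ol
Product: 6 1-methoxy-4-({[(3R)-1-phenylhex-5-en-3-yl]oxy}methyl)benzene (PMB ether of 4), via sodium alkoxide 5 (not isolated)
Conditions: NaH, PMBCl, n-Bu4NI (cat.), THF/DMF, 0 °C to rt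
Reagents that add atoms: 4-methoxybenzyl chloride, COc1ccc(CCl)cc1
Why: Williamson etherification of the only hydroxyl group gives an ether that withstands the bases, organolithium reagents and IBr used later and can be removed oxidatively in the presence of acetonide, acrylate and alkenes.

Step 3
Reactants: 6 PMB ether of 4
Product: 8 (3R)-3-[(4-methoxybenzyl)oxy]-5-phenylpentanal, via vicinal diol 7 (not isolated)
Conditions: OsO4 (cat.), NaIO4, 2,6-lutidine, dioxane/H2O (3:1), rt
Reagents that add atoms: osmium tetroxide, O=[Os](=O)(=O)=O (catalytic oxygen carrier); sodium periodate, [Na+].[O-]I(=O)(=O)=O (oxygen source)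
Why: Lemieux–Johnson cleavage, in which OsO4 dihydroxylates the only alkene, NaIO4 cleaves the diol, and 2,6-lutidine keeps the medium near neutral so that the β-alkoxy aldehyde should not eliminate (C8' is not α to the carbonyl and cannot epimerise).

Step 4
Reactants: 8 (3R)-3-[(4-methoxybenzyl)oxy]-5-phenylpentanal; 2 allylmagnesium bromide
Product: 10 (4R,6R)-6-[(4-methoxybenzyl)oxy]-8-phenyloct-1-en-4-ol, via diisopinocampheylborinate 9 (not isolated)
Conditions: (+)-Ipc2BOMe [from (−)-α-pinene], 2, Et2O, 0 °C to rt; 8, −78 °C; then aq. NaOH, H2O2, rt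
Reagents that add atoms: none
Why: Brown allylboration under reagent control with the enantiomeric borane, which attacks the Re face and sets C6' as R, that is anti to the C8' ether.

Step 5
Reactants: 10 (4R,6R)-6-[(4-methoxybenzyl)oxy]-8-phenyloct-1-en-4-ol
Product: 11 tert-butyl (4R,6R)-6-[(4-methoxybenzyl)oxy]-8-phenyloct-1-en-4-yl carbonate
Conditions: Boc2O, DMAP (cat.), MeCN, rt
Reagents that add atoms: di-tert-butyl dicarbonate, CC(C)(C)OC(=O)OC(=O)OC(C)(C)C
Why: DMAP-catalysed acylation of the secondary alcohol installs the internal oxygen nucleophile for the next step and touches no stereocentre.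

Step 6
Reactants: 11 tert-butyl carbonate of 10
Product: 12 (4S,6S)-4-(iodomethyl)-6-{(2R)-2-[(4-methoxybenzyl)oxy]-4-phenylbutyl}-1,3-dioxan-2-one (cis)
Conditions: IBr, toluene, −85 °C; then aq. Na2S2O3/NaHCO3
Reagents that add atoms: iodine monobromide, BrI
Why: Iodocarbonate cyclisation of a homoallylic tert-butyl carbonate, in which IBr activates the terminal alkene, the carbonyl oxygen attacks C4' in a 6-exo mode through a chair with both side chains equatorial (setting C4' syn to C6'), and bromide takes the tert-butyl group.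

Step 7
Reactants: 12 cis iodocarbonate
Product: 14 (2S,4R)-4-[(4-methoxybenzyl)oxy]-1-[(2S)-oxiran-2-yl]-6-phenylhexan-2-ol, via iodo diol 13 (not isolated)
Conditions: K2CO3, MeOH, 0 °C to rt
Reagents that add atoms: none
Why: Carbonate methanolysis followed by intramolecular Williamson closure, in which the C4' alkoxide displaces iodide at C3' so that the C4'–O bond and its configuration are kept.

Step 8
Reactants: 14 epoxy alcohol; 15 lithium acetylide–ethylenediamine complex (LiC≡CH·H2NCH2CH2NH2)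
Product: 16 (4R,6R,8R)-8-[(4-methoxybenzyl)oxy]-10-phenyldec-1-yne-4,6-diol
Conditions: 15 (excess), DMSO, 0 °C to rt; then H2O
Reagents that add atoms: none
Why: SN2 opening of a terminal epoxide by acetylide at the unhindered C3' in DMSO, where the free C6' hydroxyl only costs one extra equivalent of base and C4' is not touched.

Step 9
Reactants: 16 (4R,6R,8R)-diol
Product: 17 (4S,6R)-4-{(2R)-2-[(4-methoxybenzyl)oxy]-4-phenylbutyl}-2,2-dimethyl-6-(prop-2-yn-1-yl)-1,3-dioxane
Conditions: Me2C(OMe)2, PPTS (cat.), CH2Cl2, rt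
Reagents that add atoms: 2,2-dimethoxypropane, COC(C)(C)OC
Why: Acid-catalysed transketalisation, in which the syn 1,3-diol gives a chair dioxane with both side chains equatorial while PMB ether and alkyne are inert to PPTS.

Step 10
Reactants: 17 acetonide alkyne
Product: 20 4-[(4R,6S)-6-{(2R)-2-[(4-methoxybenzyl)oxy]-4-phenylbutyl}-2,2-dimethyl-1,3-dioxan-4-yl]but-2-ynal, via lithium acetylide 18 (not isolated), via lithium hemiaminal alkoxide 19 (not isolated)
Conditions: n-BuLi, THF, −78 °C; DMF, −78 to 0 °C; poured into aq. KH2PO4/MTBE, 0 °C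
Reagents that add atoms: N,N-dimethylformamide, CN(C)C=O
Why: Formylation of a lithium acetylide with DMF, whose tetrahedral adduct survives until the reverse quench into phosphate buffer, which ties up dimethylamine before it can add to the ynal.

Step 11
Reactants: 20 ynal; 2 allylmagnesium bromide
Product: 22 (4S)-7-[(4R,6S)-6-{(2R)-2-[(4-methoxybenzyl)oxy]-4-phenylbutyl}-2,2-dimethyl-1,3-dioxan-4-yl]hept-1-en-5-yn-4-ol, via diisopinocampheylborinate 21 (not isolated)
Conditions: (−)-Ipc2BOMe [from (+)-α-pinene], 2, Et2O, 0 °C to rt; 20, −100 to −78 °C; then aq. NaOH, H2O2, rt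
Reagents that add atoms: none
Why: Brown allylboration of an ynal, in which Si-face attack through the chair transition state sets C6 as S under reagent control (the alkynyl group outranks allyl, hence the change of letter relative to step 1) and the distant acetonide stereocentres have no influence.

Step 12
Reactants: 22 propargylic alcohol
Product: 23 (4S,5Z)-7-[(4R,6S)-6-{(2R)-2-[(4-methoxybenzyl)oxy]-4-phenylbutyl}-2,2-dimethyl-1,3-dioxan-4-yl]hepta-1,5-dien-4-ol
Conditions: H2 (1 atm), Pd/CaCO3 poisoned with Pb(OAc)2 (Lindlar catalyst), quinoline, EtOAc, rt, stopped after one equivalent of H2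
Reagents that add atoms: none
Why: Lindlar semihydrogenation delivers one H2 in a syn sense to give the cis C1'=C2' alkene, and the alkyne binds far more strongly than the monosubstituted alkene, so it is consumed first and the reaction can be stopped in time.

Step 13
Reactants: 23 cis dienol; 24 acryloyl chloride
Product: 25 (4S,5Z)-7-[(4R,6S)-6-{(2R)-2-[(4-methoxybenzyl)oxy]-4-phenylbutyl}-2,2-dimethyl-1,3-dioxan-4-yl]hepta-1,5-dien-4-yl prop-2-enoate
Conditions: 24, Et3N, DMAP (cat.), CH2Cl2, 0 °C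
Reagents that add atoms: none
Why: DMAP-catalysed esterification of the only free hydroxyl with an acid chloride at low temperature proceeds with retention at C6 because the C6–O bond is not broken.

Step 14
Reactants: 25 PMB-protected acrylate
Product: 26 (4S,5Z)-7-{(4R,6S)-6-[(2R)-2-hydroxy-4-phenylbutyl]-2,2-dimethyl-1,3-dioxan-4-yl}hepta-1,5-dien-4-yl prop-2-enoate
Conditions: DDQ, CH2Cl2/pH 7 phosphate buffer (10:1), 0 °C to rt
Reagents that add atoms: none
Why: Oxidative PMB cleavage, in which DDQ abstracts hydride only from the electron-rich benzylic position, water traps the oxocarbenium ion, the buffer protects the acetonide, and acrylate and unconjugated alkenes are not oxidised.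

Step 15
Reactants: 26 C8' alcohol
Product: 27 (4S,5Z)-7-{(4R,6R)-6-[(2R)-2-acetoxy-4-phenylbutyl]-2,2-dimethyl-1,3-dioxan-4-yl}hepta-1,5-dien-4-yl prop-2-enoate
Conditions: Ac2O, Et3N, DMAP (cat.), CH2Cl2, rt
Reagents that add atoms: acetic anhydride, CC(=O)OC(C)=O
Why: DMAP-catalysed acetylation of the single free secondary alcohol, done now so that no acylation or base is needed once the lactone exists.

Step 16
Reactants: 27 C6 acrylate triene
Product: 28 (2R)-1-[(4R,6R)-2,2-dimethyl-6-{(2Z)-3-[(2S)-6-oxo-3,6-dihydro-2H-pyran-2-yl]prop-2-en-1-yl}-1,3-dioxan-4-yl]-4-phenylbutan-2-yl acetate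
Conditions: RuCl2(=CHPh)(PCy3)2 (first-generation Grubbs catalyst, 10 mol %, two portions), CH2Cl2 (0.003 M), reflux, argon sparge
Reagents that add atoms: none
Why: Olefin metathesis by the alkylidene/metallacyclobutane mechanism: the ruthenium benzylidene exchanges first with the monosubstituted, electron-neutral allyl terminus to place the metal on C4, this alkylidene adds across the acrylate C=C in an intramolecular [2+2] step, and cycloreversion releases the C3=C4 lactone and Ru=CH2, which carries the chain with loss of ethylene. The closest known reaction type is ring-closing metathesis of acrylates of homoallylic alcohols to 6-substituted 5,6-dihydropyran-2-ones, including cases with a 1-alkenyl group on C6. The one ring closes as a six-membered ring with an endocyclic, necessarily cis alkene, driven by escape of ethylene at reflux and favoured over dimerisation by high dilution. No stereocentre is formed, and C6, C4', C6' and C8' are spectators. The step needs chemoselectivity for the two terminal alkenes over the internal cis C1'=C2' alkene, which from C4 could only close a cyclobutene, which could give a butenolide only if the catalyst loaded on an alkene it avoids, and which is 1,2-disubstituted and flanked by C6. The bis(phosphine) catalyst is chosen because it hardly touches such internal alkenes, which also guards the cis geometry, while acetonide and acetate leave no free hydroxyl to bind ruthenium or to take over the acetyl group.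

Step 17
Reactants: 28 acetonide of the target
Product: 29 (6S)-6-[(1Z,4R,6R,8R)-8-acetoxy-4,6-dihydroxy-10-phenyldec-1-en-1-yl]-5,6-dihydro-2H-pyran-2-one
Conditions: AcOH/H2O (4:1), rt
Reagents that add atoms: none
Why: Acid-catalysed acetal hydrolysis under conditions too mild for acetate, lactone or alkenes, in a weakly acidic medium that avoids the base-promoted shift of the acetyl group from O8' to O6'.

Compound list
1 | 3-phenylpropanal | O=CCCc1ccccc1 | starting material
2 | allylmagnesium bromide | C=CC[Mg]Br | starting material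
3 | (3R)-1-phenylhex-5-en-3-yl diisopinocampheylborinate (Ipc from (+)-α-pinene) | O([C@H](CCc1ccccc1)CC=C)B([C@@H]1C[C@@H]2C[C@H]([C@H]1C)C2(C)C)[C@@H]1C[C@@H]2C[C@H]([C@H]1C)C2(C)C | intermediate
4 | (3R)-1-phenylhex-5-en-3-ol | O[C@H](CCc1ccccc1)CC=C | intermediate
5 | sodium (3R)-1-phenylhex-5-en-3-olate | [Na+].[O-][C@H](CCc1ccccc1)CC=C | intermediate
6 | 1-methoxy-4-({[(3R)-1-phenylhex-5-en-3-yl]oxy}methyl)benzene | COc1ccc(CO[C@H](CCc2ccccc2)CC=C)cc1 | intermediate
7 | (2RS,4R)-4-[(4-methoxybenzyl)oxy]-6-phenylhexane-1,2-diol | COc1ccc(CO[C@H](CCc2ccccc2)CC(O)CO)cc1 | intermediate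
8 | (3R)-3-[(4-methoxybenzyl)oxy]-5-phenylpentanal | COc1ccc(CO[C@H](CCc2ccccc2)CC=O)cc1 | intermediate
9 | (4R,6R)-6-[(4-methoxybenzyl)oxy]-8-phenyloct-1-en-4-yl diisopinocampheylborinate (Ipc from (−)-α-pinene) | COc1ccc(CO[C@H](CCc2ccccc2)C[C@H](OB([C@H]2C[C@H]3C[C@@H]([C@@H]2C)C3(C)C)[C@H]2C[C@H]3C[C@@H]([C@@H]2C)C3(C)C)CC=C)cc1 | intermediate
10 | (4R,6R)-6-[(4-methoxybenzyl)oxy]-8-phenyloct-1-en-4-ol | COc1ccc(CO[C@H](CCc2ccccc2)C[C@H](O)CC=C)cc1 | intermediate
11 | tert-butyl (4R,6R)-6-[(4-methoxybenzyl)oxy]-8-phenyloct-1-en-4-yl carbonate | COc1ccc(CO[C@H](CCc2ccccc2)C[C@H](OC(=O)OC(C)(C)C)CC=C)cc1 | intermediate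
12 | (4S,6S)-4-(iodomethyl)-6-{(2R)-2-[(4-methoxybenzyl)oxy]-4-phenylbutyl}-1,3-dioxan-2-one | COc1ccc(CO[C@H](CCc2ccccc2)C[C@H]2C[C@@H](CI)OC(=O)O2)cc1 | intermediate
13 | (2S,4R,6R)-1-iodo-6-[(4-methoxybenzyl)oxy]-8-phenyloctane-2,4-diol | COc1ccc(CO[C@H](CCc2ccccc2)C[C@H](O)C[C@H](O)CI)cc1 | intermediate
14 | (2S,4R)-4-[(4-methoxybenzyl)oxy]-1-[(2S)-oxiran-2-yl]-6-phenylhexan-2-ol | COc1ccc(CO[C@H](CCc2ccccc2)C[C@H](O)C[C@H]2CO2)cc1 | intermediate
15 | lithium acetylide–ethylenediamine complex | [Li]C#C.NCCN | starting material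
16 | (4R,6R,8R)-8-[(4-methoxybenzyl)oxy]-10-phenyldec-1-yne-4,6-diol | COc1ccc(CO[C@H](CCc2ccccc2)C[C@H](O)C[C@H](O)CC#C)cc1 | intermediate
17 | (4S,6R)-4-{(2R)-2-[(4-methoxybenzyl)oxy]-4-phenylbutyl}-2,2-dimethyl-6-(prop-2-yn-1-yl)-1,3-dioxane | COc1ccc(CO[C@H](CCc2ccccc2)C[C@H]2C[C@@H](CC#C)OC(C)(C)O2)cc1 | intermediate
18 | lithium acetylide of 17 | COc1ccc(CO[C@H](CCc2ccccc2)C[C@H]2C[C@@H](CC#C[Li])OC(C)(C)O2)cc1 | intermediate
19 | lithium alkoxide of the DMF adduct of 18 (hemiaminal carbon unassigned) | COc1ccc(CO[C@H](CCc2ccccc2)C[C@H]2C[C@@H](CC#CC(O[Li])N(C)C)OC(C)(C)O2)cc1 | intermediate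
20 | 4-[(4R,6S)-6-{(2R)-2-[(4-methoxybenzyl)oxy]-4-phenylbutyl}-2,2-dimethyl-1,3-dioxan-4-yl]but-2-ynal | COc1ccc(CO[C@H](CCc2ccccc2)C[C@H]2C[C@@H](CC#CC=O)OC(C)(C)O2)cc1 | intermediate
21 | diisopinocampheylborinate of 22 (Ipc from (+)-α-pinene) | COc1ccc(CO[C@H](CCc2ccccc2)C[C@H]2C[C@@H](CC#C[C@@H](OB([C@@H]3C[C@@H]4C[C@H]([C@H]3C)C4(C)C)[C@@H]3C[C@@H]4C[C@H]([C@H]3C)C4(C)C)CC=C)OC(C)(C)O2)cc1 | intermediate
22 | (4S)-7-[(4R,6S)-6-{(2R)-2-[(4-methoxybenzyl)oxy]-4-phenylbutyl}-2,2-dimethyl-1,3-dioxan-4-yl]hept-1-en-5-yn-4-ol | COc1ccc(CO[C@H](CCc2ccccc2)C[C@H]2C[C@@H](CC#C[C@@H](O)CC=C)OC(C)(C)O2)cc1 | intermediate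
23 | (4S,5Z)-7-[(4R,6S)-6-{(2R)-2-[(4-methoxybenzyl)oxy]-4-phenylbutyl}-2,2-dimethyl-1,3-dioxan-4-yl]hepta-1,5-dien-4-ol | COc1ccc(CO[C@H](CCc2ccccc2)C[C@H]2C[C@@H](C/C=C\[C@@H](O)CC=C)OC(C)(C)O2)cc1 | intermediate
24 | acryloyl chloride | C=CC(=O)Cl | starting material
25 | (4S,5Z)-7-[(4R,6S)-6-{(2R)-2-[(4-methoxybenzyl)oxy]-4-phenylbutyl}-2,2-dimethyl-1,3-dioxan-4-yl]hepta-1,5-dien-4-yl prop-2-enoate | COc1ccc(CO[C@H](CCc2ccccc2)C[C@H]2C[C@@H](C/C=C\[C@@H](OC(=O)C=C)CC=C)OC(C)(C)O2)cc1 | intermediate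
26 | (4S,5Z)-7-{(4R,6S)-6-[(2R)-2-hydroxy-4-phenylbutyl]-2,2-dimethyl-1,3-dioxan-4-yl}hepta-1,5-dien-4-yl prop-2-enoate | O[C@H](CCc1ccccc1)C[C@H]1C[C@@H](C/C=C\[C@@H](OC(=O)C=C)CC=C)OC(C)(C)O1 | intermediate
27 | (4S,5Z)-7-{(4R,6R)-6-[(2R)-2-acetoxy-4-phenylbutyl]-2,2-dimethyl-1,3-dioxan-4-yl}hepta-1,5-dien-4-yl prop-2-enoate | CC(=O)O[C@H](CCc1ccccc1)C[C@H]1C[C@@H](C/C=C\[C@@H](OC(=O)C=C)CC=C)OC(C)(C)O1 | intermediate
28 | (2R)-1-[(4R,6R)-2,2-dimethyl-6-{(2Z)-3-[(2S)-6-oxo-3,6-dihydro-2H-pyran-2-yl]prop-2-en-1-yl}-1,3-dioxan-4-yl]-4-phenylbutan-2-yl acetate | CC(=O)O[C@H](CCc1ccccc1)C[C@H]1C[C@@H](C/C=C\[C@@H]2CC=CC(=O)O2)OC(C)(C)O1 | intermediate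
29 | (6S)-6-[(1Z,4R,6R,8R)-8-acetoxy-4,6-dihydroxy-10-phenyldec-1-en-1-yl]-5,6-dihydro-2H-pyran-2-one | CC(=O)O[C@H](CCc1ccccc1)C[C@H](O)C[C@H](O)C/C=C\[C@@H]1CC=CC(=O)O1 | target

Total step count: 17. Longest linear sequence: 17 steps (1 to 29); the route is fully linear.

Steps most likely to fail

Step 16.
- **What may go wrong:** the electron-poor acrylate may be engaged so slowly that the catalyst dies first. The cis C1'=C2' alkene may also enter metathesis, with loss of its geometry or of the side chain.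
- **Fallback:** the ring is closed while C1'–C2' is still a triple bond, and the cis alkene is made afterwards. The detour sets out from 22. Acryloylation with 24 (Et3N, DMAP, CH2Cl2, 0 °C) should give the alkynyl acrylate F1. DDQ in buffered CH2Cl2 should then give the C8' alcohol F2, and Ac2O, Et3N and DMAP the C8' acetate F3. Ring-closing metathesis of F3 with RuCl2(=CHPh)(PCy3)2 has no further alkene to choose, and the C4 alkylidene could reach the alkyne only through a cyclobutene, so it should give the alkynyl lactone F4. Semihydrogenation of F4 over Pd/CaCO3 poisoned with Pb(OAc)2 and quinoline, with no terminal alkene left in the molecule, comes back to the route at 28.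

Step 12.
- **What may go wrong:** hydrogen uptake may run on into the terminal alkene once the alkyne is used up, or the alkene may isomerise from cis to trans on the metal.
- **Fallback:** the triple bond is reduced before the allyl group exists. The detour sets out from 17. Lithiation (n-BuLi, THF, −78 °C) and paraformaldehyde should give the propargylic alcohol F5. Its semihydrogenation over the same poisoned palladium has no other alkene to spare and should give the cis allylic alcohol F6. MnO2 in CH2Cl2 should give the cis enal F7, which is used at once and cold because it can isomerise. Brown allylboration with the borane from (−)-Ipc2BOMe and 2 at −78 °C, by way of the diisopinocampheylborinate F8, comes back to the route at 23. The alkenyl group ranks like the alkynyl group, so the same reagent gives 6S.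

Step 11.
- **What may go wrong:** facial selectivity may be poor on the slim, rod-like ynal. This is made worse by a hard separation of C6 epimers whose other stereocentres lie far away.
- **Fallback:** C6 is set by reduction instead of C–C bond formation. The detour sets out from 22 of insufficient purity at C6. Dess–Martin periodinane (NaHCO3, CH2Cl2, 0 °C) should give the ynone F9, which is handled cold and without base because its C5 methylene is doubly activated. Noyori-type asymmetric transfer hydrogenation follows, with the base-free complex Ru[(S,S)-TsDPEN](p-cymene) in i-PrOH. This catalyst places the alkynyl group where an aryl group would sit, so it should return the 6S alcohol and rejoin the route at 22.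

Further compounds
F1 | step 16 | (4S)-7-[(4R,6S)-6-{(2R)-2-[(4-methoxybenzyl)oxy]-4-phenylbutyl}-2,2-dimethyl-1,3-dioxan-4-yl]hept-1-en-5-yn-4-yl prop-2-enoate | COc1ccc(CO[C@H](CCc2ccccc2)C[C@H]2C[C@@H](CC#C[C@@H](OC(=O)C=C)CC=C)OC(C)(C)O2)cc1
F2 | step 16 | (4S)-7-{(4R,6S)-6-[(2R)-2-hydroxy-4-phenylbutyl]-2,2-dimethyl-1,3-dioxan-4-yl}hept-1-en-5-yn-4-yl prop-2-enoate | O[C@H](CCc1ccccc1)C[C@H]1C[C@@H](CC#C[C@@H](OC(=O)C=C)CC=C)OC(C)(C)O1
F3 | step 16 | (4S)-7-{(4R,6R)-6-[(2R)-2-acetoxy-4-phenylbutyl]-2,2-dimethyl-1,3-dioxan-4-yl}hept-1-en-5-yn-4-yl prop-2-enoate | CC(=O)O[C@H](CCc1ccccc1)C[C@H]1C[C@@H](CC#C[C@@H](OC(=O)C=C)CC=C)OC(C)(C)O1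
F4 | step 16 | (2R)-1-[(4R,6R)-2,2-dimethyl-6-{3-[(2S)-6-oxo-3,6-dihydro-2H-pyran-2-yl]prop-2-yn-1-yl}-1,3-dioxan-4-yl]-4-phenylbutan-2-yl acetate | CC(=O)O[C@H](CCc1ccccc1)C[C@H]1C[C@@H](CC#C[C@@H]2CC=CC(=O)O2)OC(C)(C)O1
F5 | step 12 | 4-[(4R,6S)-6-{(2R)-2-[(4-methoxybenzyl)oxy]-4-phenylbutyl}-2,2-dimethyl-1,3-dioxan-4-yl]but-2-yn-1-ol | COc1ccc(CO[C@H](CCc2ccccc2)C[C@H]2C[C@@H](CC#CCO)OC(C)(C)O2)cc1
F6 | step 12 | (2Z)-4-[(4R,6S)-6-{(2R)-2-[(4-methoxybenzyl)oxy]-4-phenylbutyl}-2,2-dimethyl-1,3-dioxan-4-yl]but-2-en-1-ol | COc1ccc(CO[C@H](CCc2ccccc2)C[C@H]2C[C@@H](C/C=C\CO)OC(C)(C)O2)cc1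
F7 | step 12 | (2Z)-4-[(4R,6S)-6-{(2R)-2-[(4-methoxybenzyl)oxy]-4-phenylbutyl}-2,2-dimethyl-1,3-dioxan-4-yl]but-2-enal | COc1ccc(CO[C@H](CCc2ccccc2)C[C@H]2C[C@@H](C/C=C\C=O)OC(C)(C)O2)cc1
F8 | step 12 | diisopinocampheylborinate of 23 (Ipc from (+)-α-pinene) | COc1ccc(CO[C@H](CCc2ccccc2)C[C@H]2C[C@@H](C/C=C\[C@@H](OB([C@@H]3C[C@@H]4C[C@H]([C@H]3C)C4(C)C)[C@@H]3C[C@@H]4C[C@H]([C@H]3C)C4(C)C)CC=C)OC(C)(C)O2)cc1
F9 | step 11 | 7-[(4R,6S)-6-{(2R)-2-[(4-methoxybenzyl)oxy]-4-phenylbutyl}-2,2-dimethyl-1,3-dioxan-4-yl]hept-1-en-5-yn-4-one | COc1ccc(CO[C@H](CCc2ccccc2)C[C@H]2C[C@@H](CC#CC(=O)CC=C)OC(C)(C)O2)cc1
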